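**Assumptions:** (2E,6E)-farnesol is commercial and achiral. The Shi ketone enantiomer is chosen to give the (S)-epoxides shown. The C10 configuration set in Step 2 is irrelevant because it is oxidised in Step 4. (S)-Me-CBS is taken to give the (10R)-alcohol by analogy with acetophenone.

**Retrosynthesis**
- The target (12) comes from catalyst-controlled mono-reduction of the symmetric diketone 11. Each half is a trans-fused cyclohexene–oxepane.
- 11 comes from Ni(0) Wurtz-type homocoupling of the allylic bromide 10, which forms the squalene-type C1–C1′ bridge.
- 10, 8, 7 and 6 all derive from the bicycle 6. It is formed in one operation from the diepoxide 5 by an epoxide–epoxide–alkene cascade: the cyclohexene (C2–C7 bond) and the oxepane (C6–O–C11) close together.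
- 5 comes from Shi organocatalytic asymmetric diepoxidation of farnesyl acetate (3), which sets C6/C7. 3 comes from achiral farnesol (1).

---

**Step 1**
Reactants: 1 (2E,6E)-farnesol; 2 acetic anhydride
Product: 3 (2E,6E)-farnesyl acetate
Conditions: Ac2O, pyridine, DMAP (cat.), CH2Cl2, 0 °C → 25 °C
Reagents that add atoms: Ac2O, CC(=O)OC(C)=O
Why: Standard O-acylation. The acetate deactivates the C2=C3 alkene towards both dioxirane epoxidation (Step 2) and, moderately, the cascade (Step 3).

**Step 2**
Reactants: 3 farnesyl acetate; 4 potassium peroxymonosulfate (Oxone)
Product: 5 (6S,7S,10S)-6,7:10,11-diepoxyfarnesyl acetate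
Conditions: fructose-derived Shi ketone (0.6 equiv, added in portions), Oxone (6 equiv), K2CO3, Bu4NHSO4, MeCN/DMM/aq Na2B4O7–EDTA (pH ≈ 10.5), 0 °C
Reagents that add atoms: Oxone (KHSO5), OOS(=O)(=O)[O-].[K+], which is the source of both epoxide oxygens
Why: Shi asymmetric epoxidation (organocatalytic dioxirane, spiro transition state) epoxidises the two most electron-rich, accessible alkenes, the terminal and the 6,7 E-alkene, while the allylic-acetate C2=C3 alkene stays untouched. The chiral ketone sets C6 and C7 as the trans-(6S,7S) epoxide, and C10 as S.

**Step 3**
Reactants: 5 diepoxide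
Product: 6 bicyclic hydroxy acetate, (6S,7S,10S); the cyclohexene–oxepane with the tetrasubstituted ring alkene, CH2OAc on C2, and a secondary C10–OH
Conditions: Me2AlCl (1.5 equiv), CH2Cl2, −78 → −30 °C; aq. Rochelle salt work-up
Reagents that add atoms: none (isomerisation)
Why: Proposed new method: the Lewis acid ionises the tertiary C11 end of the 10,11-epoxide. The 6,7-epoxide oxygen (or, equivalently, C6–OH after an epoxide-ene step) delivers O to C11, while the C2=C3 alkene attacks C7 anti to the C7–O bond in a chair transition state. This closes the cyclohexene and the 7-endo oxepane, and E1 loss of the axial H-2 gives the tetrasubstituted alkene. The closest known reactions are epoxide-initiated polyene cyclisation and epoxide-opening cascades in which an epoxide oxygen acts as nucleophile, here applied to an oxepane-forming 7-endo closure. C7 is set by inversion, giving the trans-fused ring junction with O and C8 diequatorial; C6 and C10 are retained.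

**Step 4**
Reactants: 6 hydroxy acetate
Product: 7 keto acetate
Conditions: Dess–Martin periodinane (1.5 equiv), NaHCO3, CH2Cl2, 0 °C → 25 °C
Reagents that add atoms: none
Why: Oxidation of the hindered secondary alcohol to the ketone destroys the C10 stereocentre, so all diastereomeric cascade products converge. The alkene, ether and acetate are untouched.

**Step 5**
Reactants: 7 keto acetate
Product: 8 keto allylic alcohol
Conditions: K2CO3, MeOH, 25 °C
Reagents that add atoms: none (the acetyl group leaves as MeOAc)
Why: Mild methanolysis of the primary allylic acetate. The ketone has no enolisable centre on the gem-dimethyl side, and no stereocentre is affected.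

**Step 6**
Reactants: 8 keto allylic alcohol; 9 tetrabromomethane
Product: 10 keto allylic bromide
Conditions: CBr4, PPh3, CH2Cl2, 0 °C; crude used immediately
Reagents that add atoms: CBr4, BrC(Br)(Br)Br (PPh3 leaves as Ph3P=O)
Why: Appel reaction on the unhindered primary allylic alcohol, with SN2 displacement and no allylic transposition. The ketone and ether survive.

**Step 7**
Reactants: 10 allylic bromide (2 equiv)
Product: 11 C1–C1′-linked diketone (C2-symmetric)
Conditions: Ni(cod)2 (1.2 equiv), DMF, 0 → 25 °C
Reagents that add atoms: none (the two bromides leave as NiBr2)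
Why: Semmelhack-type Ni(0) reductive allyl–allyl homocoupling via a bis(π-allyl)nickel species. It couples at the primary termini, as in farnesyl bromide to squalene, and tolerates the hindered ether and ketone.

**Step 8**
Reactants: 11 diketone
Product: 12 target
Conditions: (S)-Me-CBS (0.3 equiv), BH3·SMe2 (0.4 equiv), THF, −20 °C; MeOH quench; recovered diketone and diol are recycled with DMP
Reagents that add atoms: none (adds only H)
Why: Corey–Bakshi–Shibata reduction is catalyst-controlled. The CMe2(OR) group is the large substituent and the CH2 the small one, so the (S)-catalyst delivers the (10R)-alcohol. Substoichiometric hydride gives statistical desymmetrisation (up to about 50% mono-alcohol), and the other alkenes and ethers are inert.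

---

**Compound list**

| No. | Name | SMILES | Role |
|---|---|---|---|
| 1 | (2E,6E)-farnesol | OC/C=C(\C)CC/C=C(\C)CCC=C(C)C | starting material |
| 2 | acetic anhydride | CC(=O)OC(C)=O | starting material (reagent) |
| 3 | (2E,6E)-farnesyl acetate | CC(=O)OC/C=C(\C)CC/C=C(\C)CCC=C(C)C | intermediate |
| 4 | potassium peroxymonosulfate | OOS(=O)(=O)[O-].[K+] | starting material (reagent) |
| 5 | (6S,7S,10S)-6,7:10,11-diepoxyfarnesyl acetate | CC(=O)OC/C=C(\C)CC[C@@H]1O[C@@]1(C)CC[C@@H]1OC1(C)C | intermediate |
| 6 | bicyclic hydroxy acetate (cyclohexene–oxepane, 10-OH) | CC1=C(COC(C)=O)[C@]2(C)CC[C@H](O)C(C)(C)O[C@H]2CC1 | intermediate |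
| 7 | keto acetate | CC1=C(COC(C)=O)[C@]2(C)CCC(=O)C(C)(C)O[C@H]2CC1 | intermediate |
| 8 | keto allylic alcohol | CC1=C(CO)[C@]2(C)CCC(=O)C(C)(C)O[C@H]2CC1 | intermediate |
| 9 | tetrabromomethane | BrC(Br)(Br)Br | starting material (reagent) |
| 10 | keto allylic bromide | CC1=C(CBr)[C@]2(C)CCC(=O)C(C)(C)O[C@H]2CC1 | intermediate |
| 11 | symmetric diketone dimer | CC1=C(CCC2=C(C)CC[C@@H]3OC(C)(C)C(=O)CC[C@@]23C)[C@]2(C)CCC(=O)C(C)(C)O[C@H]2CC1 | intermediate |
| 12 | target | CC1=C(CCC2=C(C)CC[C@@H]3OC(C)(C)[C@H](O)CC[C@@]23C)[C@]2(C)CCC(=O)C(C)(C)O[C@H]2CC1 | target |

**Total steps:** 8. **Longest linear sequence:** 8 (1 → 3 → 5 → 6 → 7 → 8 → 10 → 11 → 12).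

**Three steps most likely to fail**
1. **Step 3 (the proposed new cascade).** Risks are 6-exo tetrahydropyran formation instead of 7-endo closure, Meinwald rearrangement, and mis-placed alkene. Fallback (known chemistry, stepwise):
   - Make the terminal bromohydrin of 3 with NBS/aq. THF and silylate it.
   - Shi-epoxidise the 6,7-alkene and run a Me2AlCl epoxy-olefin cyclisation.
   - Close the 10,11-epoxide with K2CO3/MeOH, then effect a CSA-mediated 7-endo epoxy-alcohol closure to reach 6 (or its C10 epimer), which oxidises to 7.
2. **Step 7.** The allylic bromide is hindered and contains a ketone, so the Ni(0) homocoupling may stall or give reduction. Fallback: Biellmann coupling.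
   - Reduce and silylate the ketone.
   - Convert the bromide to the allylic phenyl sulfone.
   - Couple the sulfonyl anion with a second equivalent of the protected bromide, then desulfonylate with Pd/LiBHEt3.
   - Deprotect and oxidise to give 11.
3. **Step 8.** CBS facial selectivity on this hindered α-alkoxy ketone is unproven, and desymmetrisation is only statistical. Fallback: reverse the order.
   - Reduce both ketones of 11 completely with (S)-CBS/BH3 to the C2-symmetric (10R,10′R)-diol.
   - Mono-oxidise one carbinol with substoichiometric DMP or TEMPO/PIDA, recycling the diol and over-oxidised diketone.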